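**Assumptions (one line):** (R)-(−)-carvone, 5-bromo-2-methylpent-2-ene and methyl 3-bromo-4-hydroxybenzoate are bought; the C6 epimers of **4** are not separated.

## Retrosynthetic overview
1. Cleave the C11–aryl bond by photoredox/Ni decarboxylative arylation of the 9β-CH2CO2H drim-7-ene acid **13** with aryl bromide **2**.
2. Set C9 and the Δ7 alkene by a suprafacial Johnson–Claisen of a 7β-allylic alcohol. That alcohol comes from the ring-B enone by Luche reduction and Re2O7 1,3-transposition.
3. Form the C4 quaternary centre by photochemical deoxygenative methylation of a ring-A tertiary alcohol. Methyl enters the α-face, anti to the syn-diaxial C10-Me, leaving the homoprenyl chain β-axial. The alcohol comes from Grignard addition to a ring-A ketone.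
4. Ring B is the carvone ring, which supplies C5. Ring A is closed second, by intramolecular enolate alkylation onto a trans-dialkylated carvone (C10).

## Route

**Step 1**
Reactants: **1** methyl 3-bromo-4-hydroxybenzoate
Product: **2** methyl 3-bromo-4-(tert-butyldimethylsilyloxy)benzoate
Conditions: TBSCl, imidazole, DMF, 25 °C
Reagents that add atoms: TBSCl, `CC(C)(C)[Si](C)(C)Cl`
Why: Silyl protection of the phenol so that it does not interfere with the Ni/photoredox coupling in step 12.

**Step 2**
Reactants: **3** (R)-(−)-carvone
Product: **4** (5R)-2,6-dimethyl-5-isopropenylcyclohex-2-en-1-one (C6 epimers)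
Conditions: LDA, THF, −78 °C; then MeI, −78 → 0 °C
Reagents that add atoms: iodomethane, `CI`
Why: Kinetic α′-enolate alkylation; the new C6 centre is erased again in step 3, so its configuration does not matter.

**Step 3**
Reactants: **4**
Product: **5** (5S)-6-(2-bromoethyl)-2,6-dimethyl-5-isopropenylcyclohex-2-en-1-one, with the bromoethyl trans to the isopropenyl and the methyl cis
Conditions: LDA, THF/DMPU, −78 °C; then BrCH2CH2I, −78 → 0 °C
Reagents that add atoms: 1-bromo-2-iodoethane, `BrCCI`
Why: Enolate alkylation occurs at the C–I bond, anti to the C5 isopropenyl. This sets C10 (future Me β) with the chain trans-diequatorial to the C5 substituent, which later dictates trans ring fusion.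

**Step 4**
Reactants: **5**
Product: **6** 5-acetyl-6-(2-bromoethyl)-2,6-dimethylcyclohex-2-en-1-one (same configuration as 5)
Conditions: OsO4 (2.5 mol%), NaIO4, 2,6-lutidine, dioxane/H2O, 25 °C
Reagents that add atoms: NaIO4 (oxygen source), `[Na+].[O-][I](=O)=O`
Why: Lemieux–Johnson cleavage is selective for the 1,1-disubstituted isopropenyl over the electron-poor enone alkene; no stereocentre is touched.

**Step 5**
Reactants: **6**
Product: **7** trans-fused ring-A ketone / ring-B enone; drimane-type numbering, 4-oxo, 9-oxo, Δ7, 8-Me, 10-Me β, 5-H α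
Conditions: LDA, THF, −78 → 25 °C (cat. NaI)
Reagents that add atoms: none
Why: Intramolecular enolate alkylation (6-(enolendo)-exo-tet) of the kinetic methyl-ketone enolate onto the CH2Br closes ring A. The acetyl and bromoethyl are trans-diequatorial, so the ring closes trans-fused, giving 5α-H and 10β-Me.

**Step 6**
Reactants: **7**
Product: **8** tertiary alcohol, 4-hydroxy-4-(4-methylpent-3-enyl) (C4 epimers)
Conditions: CC(C)=CCC[Mg]Br, CeCl3, THF, −78 °C
Reagents that add atoms: (4-methylpent-3-enyl)magnesium bromide, `CC(C)=CCC[Mg]Br`
Why: Organocerium 1,2-addition goes to the unhindered ring-A ketone; the neopentylic enone carbonyl next to the quaternary C10 is far less reactive. The C4 carbinol configuration is irrelevant because both epimers give the same radical in step 7.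

**Step 7**
Reactants: **8**
Product: **9** 4β-(4-methylpent-3-enyl)-4α,10β-dimethyl ketone
Conditions: N-methylbenzoxazolium triflate (alcohol activator), 2,6-lutidine, MeCN; then [Ir{dF(CF3)ppy}2(dtbbpy)]PF6 (1 mol%), NiBr2·dtbbpy (10 mol%), MeI, blue LEDs, 25 °C (one pot)
Reagents that add atoms: iodomethane, `CI`
Why: **Proposed new method:** the NHC-alcohol adduct is oxidised by the excited Ir photocatalyst and fragments to the tertiary C4 radical; a persistent Me–Ni species captures it by SH2 radical sorting. The β-face of the C4 radical is shielded by the syn-diaxial C10-Me, so CH3 adds from the α-face (Me α-equatorial, chain β-axial). Closest known chemistry: photoredox/Ni deoxygenative alkyl–alkyl coupling by radical sorting, and Reetz-type methylation of tertiary cations. It has not been shown on a hindered ring tertiary radical that is 1,3-diaxially biased by an angular methyl and sits next to a tertiary ring-fusion centre.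

**Step 8**
Reactants: **9**
Product: **10** 9β-alcohol, 7-ene
Conditions: NaBH4, CeCl3·7H2O, MeOH, −78 → 0 °C
Reagents that add atoms: none
Why: Luche 1,2-reduction; axial hydride delivery from the α-face, anti to the angular methyl, gives the equatorial 9β-OH.

**Step 9**
Reactants: **10**
Product: **11** 7β-alcohol, Δ8(9)
Conditions: Re2O7 (5 mol%), THF, 25 °C
Reagents that add atoms: none
Why: Suprafacial [3,3] 1,3-allylic transposition via the perrhenate ester keeps the oxygen on the β-face and moves it from the congested neopentylic C9 to C7. The alkene moves to C8=C9.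

**Step 10**
Reactants: **11**
Product: **12** ethyl [9β-(CH2CO2Et)] drim-7-ene ester
Conditions: MeC(OEt)3, EtCO2H (cat.), toluene, 140 °C, sealed tube
Reagents that add atoms: triethyl orthoacetate, `CCOC(C)(OCC)OCC`
Why: Johnson–Claisen rearrangement is suprafacial, so the new C9–C bond forms on the β-face from which the C7–O bond leaves. This sets C9 (CH2R β, H α) and returns the alkene to C7=C8.

**Step 11**
Reactants: **12**
Product: **13** carboxylic acid
Conditions: LiOH, THF/MeOH/H2O, 60 °C; then aq. HCl
Reagents that add atoms: lithium hydroxide/water, `[Li+].[OH-]`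
Why: Saponification; no stereocentre is affected.

**Step 12**
Reactants: **13** and **2**
Product: **14** methyl 4-OTBS-3-(drimenylmethyl)benzoate
Conditions: [Ir{dF(CF3)ppy}2(dtbbpy)]PF6 (1 mol%), NiCl2·glyme (10 mol%), dtbbpy, Cs2CO3, DMF, blue LEDs, 25 °C
Reagents that add atoms: none beyond **2**
Why: Photoredox/Ni decarboxylative Csp3–Csp2 coupling. The carboxyl radical loses CO2 to give the primary C11 radical, which is captured by Ar–Ni. C9 is untouched.

**Step 13**
Reactants: **14**
Product: **15** jaspic acid
Conditions: LiOH, THF/MeOH/H2O, 60 °C; then aq. HCl (TBAF if the silyl ether persists)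
Reagents that add atoms: water/LiOH, `O`
Why: Saponification of the methyl ester and cleavage of the aryl silyl ether.

## Compound list
1 | methyl 3-bromo-4-hydroxybenzoate | `COC(=O)c1ccc(O)c(Br)c1` | starting material
2 | methyl 3-bromo-4-(TBSO)benzoate | `COC(=O)c1ccc(O[Si](C)(C)C(C)(C)C)c(Br)c1` | intermediate
3 | (R)-(−)-carvone | `C=C(C)[C@@H]1CC=C(C)C(=O)C1` | starting material
4 | 2,6-dimethyl-5-isopropenylcyclohexenone | `C=C(C)[C@@H]1CC=C(C)C(=O)C1C` | intermediate
5 | 6-(2-bromoethyl) analogue (trans to isopropenyl) | `C=C(C)[C@@H]1CC=C(C)C(=O)[C@@]1(C)CCBr` | intermediate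
6 | 5-acetyl analogue | `CC(=O)[C@@H]1CC=C(C)C(=O)[C@@]1(C)CCBr` | intermediate
7 | trans-fused 4,9-diketone | `O=C1CCC[C@]2(C)C(=O)C(C)=CC[C@@H]12` | intermediate
8 | C4 tertiary alcohol (epimers at C4) | `CC(C)=CCCC1(O)CCC[C@]2(C)C(=O)C(C)=CC[C@@H]12` | intermediate
9 | C4-methylated ketone | `CC(C)=CCC[C@@]1(C)CCC[C@]2(C)C(=O)C(C)=CC[C@@H]12` | intermediate
10 | 9β-allylic alcohol | `CC(C)=CCC[C@@]1(C)CCC[C@]2(C)[C@@H](O)C(C)=CC[C@@H]12` | intermediate
11 | 7β-allylic alcohol, Δ8 | `CC(C)=CCC[C@@]1(C)CCC[C@]2(C)C=C(C)[C@@H](O)C[C@@H]12` | intermediate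
12 | ethyl ester | `CC(C)=CCC[C@@]1(C)CCC[C@]2(C)[C@@H](CC(=O)OCC)C(C)=CC[C@@H]12` | intermediate
13 | carboxylic acid | `CC(C)=CCC[C@@]1(C)CCC[C@]2(C)[C@@H](CC(=O)O)C(C)=CC[C@@H]12` | intermediate
14 | coupled ester/TBS ether | `CC(C)=CCC[C@@]1(C)CCC[C@]2(C)[C@@H](Cc3cc(C(=O)OC)ccc3O[Si](C)(C)C(C)(C)C)C(C)=CC[C@@H]12` | intermediate
15 | jaspic acid | `CC(C)=CCC[C@@]1(C)CCC[C@]2(C)[C@@H](Cc3cc(C(=O)O)ccc3O)C(C)=CC[C@@H]12` | target

## Totals
Total steps: 13 (including the aryl-bromide protection). Longest linear sequence: 12 (carvone → jaspic acid).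

## Three steps most likely to fail
1. **Step 7 (proposed new methylation).** Hindered tertiary-alcohol activation or methyl capture may fail, or the enone may trap the radical.
   - Fallback (known chemistry): Luche-reduce the C9 ketone of **8** and protect the secondary OH (TES). Convert the tertiary alcohol to the tertiary chloride (SOCl2) and methylate with Me2TiCl2 (Reetz-type cationic methylation, Me attacking α). Then continue at step 9.
2. **Step 9 (Re2O7 transposition).** The equilibrium or regiochemistry may be poor.
   - Fallback (known chemistry): from ketone **9**, epoxidise with H2O2/NaOH and apply Wharton (N2H4, AcOH) to give the 7α-alcohol. Oxidise with DMP to the enone and Luche-reduce (axial α-hydride) to the 7β-alcohol **11**.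
3. **Step 3 (bromoethylation of the hindered enolate).** Halogen transfer or elimination may compete.
   - Fallback (known chemistry): alkylate with allyl bromide, then hydroborate selectively at the monosubstituted alkene with 9-BBN (NaOH/H2O2). Convert the alcohol to the bromide with CBr4/PPh3 to give **5**.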